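Assumption: 2,2-dimethoxyacetaldehyde (60 % aq.), but-2-ynal and tigloyl chloride are taken as commercial. Locants are germacrane-style: C6 = lactone O–CH, C7 = ring-fusion CH, C8 = CH–O-tigloyl, C10 = C(CH3)OH, C1=C2 and C4=C5 = ring alkenes, C3 = CHOH, C11–C13 = acrylate unit; tigloyl = (2E)-2-methylbut-2-enoyl. The target is (3R,6S,7R,8R,10R), 1Z,4Z, with a cis-fused lactone.

**Retrosynthetic overview**
1. Target 21 ⇐ desilylation of 20 ⇐ ring-closing metathesis (C1=C2) of seco-diene 19; the ten-membered ring is formed last.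
2. 19 ⇐ indium Barbier 2-(alkoxycarbonyl)allylation/lactonisation of lactol 17 with allyl bromide 13 (C6–C7 bond, cis α-methylene lactone; first ring).
3. 17 ⇐ butenolide 16 ⇐ new enantioselective NHC [3+2] annulation of but-2-ynal with acrolein (sets C3, locks the C4=C5 Z geometry).
4. 13 ⇐ Morita–Baylis–Hillman/SN2' bromination of α-tigloyloxy aldehyde 10 ⇐ L-proline aldol of acetone with dimethoxyacetaldehyde (C8), then chelation-controlled vinyl addition (C10).

**Route**

Step 1
Reactants: 1 acetone; 2 2,2-dimethoxyacetaldehyde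
Product: 3 (4R)-4-hydroxy-5,5-dimethoxypentan-2-one
Conditions: L-proline (20 mol %), acetone (20 equiv)/DMSO, rt, 24 h
Reagents that add atoms: none
Why: Proline enamine aldol (List–Barbas type) in which the acetone enamine attacks the Re face of the activated, non-enolisable aldehyde through the carboxylic-acid-bridged chair transition state, setting C8 as R.

Step 2
Reactants: 3 (4R)-4-hydroxy-5,5-dimethoxypentan-2-one; 4 vinylmagnesium bromide
Product: 5 (3R,5R)-6,6-dimethoxy-3-methylhex-1-ene-3,5-diol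
Conditions: 4 (3.2 equiv), THF, −78 → −40 °C; aq. NH4Cl
Reagents that add atoms: none
Why: Chelation-controlled Grignard addition in which the magnesium alkoxide of the β-hydroxy ketone forms a six-membered chelate and vinyl attacks the face opposite the C8 substituent, giving the (3R,5R) tertiary carbinol (C10 R), with the minor epimer removed by chromatography.

Step 3
Reactants: 5 (3R,5R)-6,6-dimethoxy-3-methylhex-1-ene-3,5-diol; 6 tigloyl chloride
Product: 7 (2R,4R)-4-hydroxy-1,1-dimethoxy-4-methylhex-5-en-2-yl tiglate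
Conditions: 6 (1.2 equiv), pyridine, DMAP (10 mol %), CH2Cl2, 0 °C → rt
Reagents that add atoms: none
Why: DMAP-catalysed acylation is selective for the secondary hydroxyl over the tertiary allylic one and touches no stereocentre.

Step 4
Reactants: 7 (2R,4R)-4-hydroxy-1,1-dimethoxy-4-methylhex-5-en-2-yl tiglate
Product: 10 (2R,4R)-4-methyl-1-oxo-4-(triethylsilyloxy)hex-5-en-2-yl tiglate, via silyl ether acetal 8 (not isolated), via collidinium salt 9 (not isolated)
Conditions: TESOTf (3.5 equiv), 2,4,6-collidine (5 equiv), CH2Cl2, 0 °C → rt; then H2O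
Reagents that add atoms: triethylsilyl trifluoromethanesulfonate, CC[Si](CC)(CC)OS(=O)(=O)C(F)(F)F; water, O
Why: Kita–Fujioka acetal cleavage, in which TESOTf/collidine first silylates the tertiary hydroxyl and then converts the dimethyl acetal into a collidinium salt that water hydrolyses to the aldehyde without protic acid, so that the tertiary allylic ether and the tiglate survive and the C10 oxygen can no longer form a lactol or cyclise onto C7 later.

Step 5
Reactants: 10 (2R,4R)-4-methyl-1-oxo-4-(triethylsilyloxy)hex-5-en-2-yl tiglate; 11 methyl acrylate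
Product: 12 methyl (4R,6R)-3-hydroxy-6-methyl-2-methylidene-4-(tigloyloxy)-6-(triethylsilyloxy)oct-7-enoate (C3 epimers)
Conditions: DABCO (0.5 equiv), 11 (5 equiv), neat, 0 °C → rt, 24 h
Reagents that add atoms: none
Why: Morita–Baylis–Hillman reaction, fast for an activated α-acyloxy aldehyde, whose new carbinol centre (C7) is left as a mixture because it becomes sp2 in the next step.

Step 6
Reactants: 12 methyl (4R,6R)-3-hydroxy-6-methyl-2-methylidene-4-(tigloyloxy)-6-(triethylsilyloxy)oct-7-enoate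
Product: 13 methyl (2Z,4R,6R)-2-(bromomethyl)-6-methyl-4-(tigloyloxy)-6-(triethylsilyloxy)octa-2,7-dienoate
Conditions: NBS (1.5 equiv), Me2S (1.8 equiv), CH2Cl2, 0 °C → rt
Reagents that add atoms: N-bromosuccinimide, O=C1CCC(=O)N1Br
Why: Corey–Kim-type activation of the allylic alcohol followed by SN2' attack of bromide converges both C7 epimers on the thermodynamically preferred (Z)-2-(bromomethyl)enoate, with C8 cis to CH2Br.

Step 7
Reactants: 14 but-2-ynal; 15 acrolein
Product: 16 (5R)-5-ethenyl-4-methylfuran-2(5H)-one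
Conditions: chiral aminoindanol-derived N-mesityl triazolium chloride (10 mol %), iPr2NEt (20 mol %), 4 Å MS, toluene, −20 → 0 °C, slow addition of 14 to 15 (3 equiv)
Reagents that add atoms: none
Why: Proposed new method: the carbene adds to the more electrophilic ynal 14 to give a Breslow/allenolate intermediate whose β-carbon (homoenolate) attacks the acrolein C=O 1,2 inside the chiral pocket (C3–C4 bond, C3 set as R with the catalyst antipode chosen accordingly), and the resulting alkoxide is acylated by the Z-enoyl azolium to close the butenolide (locking the C4=C5 Z geometry) and release the carbene, the closest known reactions being NHC homoenolate [3+2] annulations of enals with aldehydes and Lewis-acid-assisted, non-enantioselective ynal–carbonyl butenolide annulations, so the new elements are an enal as the carbonyl partner, enantiocontrol and no metal co-catalyst.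

Step 8
Reactants: 16 (5R)-5-ethenyl-4-methylfuran-2(5H)-one
Product: 17 (5R)-5-ethenyl-4-methyl-2,5-dihydrofuran-2-ol (C2 epimers; ring form of (2Z,4R)-4-hydroxy-3-methylhexa-2,5-dienal)
Conditions: DIBAL-H (1.05 equiv), CH2Cl2, −78 °C; Rochelle salt (pH 7), 0 °C; used at once
Reagents that add atoms: none
Why: Partial reduction of the lactone stops at the aluminium hemiacetal at −78 °C, leaves C3 untouched, and the cold neutral work-up avoids dehydration to the furan.

Step 9
Reactants: 13 methyl (2Z,4R,6R)-2-(bromomethyl)-6-methyl-4-(tigloyloxy)-6-(triethylsilyloxy)octa-2,7-dienoate; 17 (5R)-5-ethenyl-4-methyl-2,5-dihydrofuran-2-ol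
Product: 19 (4R,5S)-5-[(1Z,3R)-3-hydroxy-2-methylpenta-1,4-dien-1-yl]-3-methylidene-4-[(1R,3R)-3-methyl-1-(tigloyloxy)-3-(triethylsilyloxy)pent-4-en-1-yl]oxolan-2-one, via hydroxy ester 18 (not isolated)
Conditions: In powder (1.5 equiv), 17 (1.3 equiv), THF/H2O (2:1), rt, 8 h; then PPTS (10 mol %), CH2Cl2, rt
Reagents that add atoms: none
Why: Indium Barbier 2-(alkoxycarbonyl)allylation through a chair Zimmerman–Traxler transition state, in which the (Z)-allylindium (C8 axial) gives the 6,7-syn adduct (cis-lactone) and the aldehyde form of the lactol approaches C7 anti to the C9 chain of the A(1,3)-locked C8 stereocentre, setting 6S,7R before the C6 hydroxyl lactonises onto the methyl ester.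

Step 10
Reactants: 19 (the seco-diene lactone of step 9)
Product: 20 (3aR,4R,6R,7Z,9R,10Z,11aS)-9-hydroxy-6,10-dimethyl-3-methylidene-2-oxo-6-(triethylsilyloxy)-2,3,3a,4,5,6,9,11a-octahydrocyclodeca[b]furan-4-yl tiglate
Conditions: Hoveyda–Grubbs II (2 × 7.5 mol %), 1,4-benzoquinone (20 mol %), toluene (1 mM), 80 °C, Ar sparge
Reagents that add atoms: none
Why: Ring-closing metathesis in which ruthenium loads on the C2 vinyl next to the free allylic hydroxyl while the bulky O10 silyl ether keeps it off the C1 vinyl (disfavouring six-ring closure onto the exocyclic methylene), the seven-ring alternative being a bridgehead alkene, and the ten-membered ring can only hold the Z alkene.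

Step 11
Reactants: 20 (the silyl-protected macrocycle of step 10)
Product: 21 (3aR,4R,6R,7Z,9R,10Z,11aS)-6,9-dihydroxy-6,10-dimethyl-3-methylidene-2-oxo-2,3,3a,4,5,6,9,11a-octahydrocyclodeca[b]furan-4-yl tiglate (target)
Conditions: HF·pyridine, pyridine, THF, 0 °C → rt
Reagents that add atoms: none
Why: Buffered fluoride cleavage of the tertiary triethylsilyl ether is compatible with the methylene lactone, the tiglate and the bis-allylic alcohol and changes no stereocentre.

**Compound list**
1 | acetone | CC(C)=O | starting material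
2 | 2,2-dimethoxyacetaldehyde | COC(OC)C=O | starting material
3 | (4R)-4-hydroxy-5,5-dimethoxypentan-2-one | CC(=O)C[C@@H](O)C(OC)OC | intermediate
4 | vinylmagnesium bromide | C=C[Mg]Br | starting material
5 | (3R,5R)-6,6-dimethoxy-3-methylhex-1-ene-3,5-diol | C=C[C@](C)(O)C[C@@H](O)C(OC)OC | intermediate
6 | tigloyl chloride, (2E)-2-methylbut-2-enoyl chloride | C/C=C(\C)C(=O)Cl | starting material
7 | (2R,4R)-4-hydroxy-1,1-dimethoxy-4-methylhex-5-en-2-yl (2E)-2-methylbut-2-enoate | C=C[C@](C)(O)C[C@@H](OC(=O)/C(C)=C/C)C(OC)OC | intermediate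
8 | (2R,4R)-1,1-dimethoxy-4-methyl-4-(triethylsilyloxy)hex-5-en-2-yl (2E)-2-methylbut-2-enoate | C=C[C@](C)(O[Si](CC)(CC)CC)C[C@@H](OC(=O)/C(C)=C/C)C(OC)OC | intermediate
9 | 1-[(2R,4R)-1-methoxy-4-methyl-2-(tigloyloxy)-4-(triethylsilyloxy)hex-5-en-1-yl]-2,4,6-trimethylpyridinium triflate (C1 epimers) | C=C[C@](C)(O[Si](CC)(CC)CC)C[C@@H](OC(=O)/C(C)=C/C)C(OC)[n+]1c(C)cc(C)cc1C.[O-]S(=O)(=O)C(F)(F)F | intermediate
10 | (2R,4R)-4-methyl-1-oxo-4-(triethylsilyloxy)hex-5-en-2-yl (2E)-2-methylbut-2-enoate | C=C[C@](C)(O[Si](CC)(CC)CC)C[C@@H](OC(=O)/C(C)=C/C)C=O | intermediate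
11 | methyl acrylate | C=CC(=O)OC | starting material
12 | methyl (4R,6R)-3-hydroxy-6-methyl-2-methylidene-4-(tigloyloxy)-6-(triethylsilyloxy)oct-7-enoate (C3 epimers) | C=C[C@](C)(O[Si](CC)(CC)CC)C[C@@H](OC(=O)/C(C)=C/C)C(O)C(=C)C(=O)OC | intermediate
13 | methyl (2Z,4R,6R)-2-(bromomethyl)-6-methyl-4-(tigloyloxy)-6-(triethylsilyloxy)octa-2,7-dienoate | C=C[C@](C)(O[Si](CC)(CC)CC)C[C@@H](OC(=O)/C(C)=C/C)/C=C(\CBr)C(=O)OC | intermediate
14 | but-2-ynal | CC#CC=O | starting material
15 | acrolein (prop-2-enal) | C=CC=O | starting material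
16 | (5R)-5-ethenyl-4-methylfuran-2(5H)-one | O=C1C=C(C)[C@H](O1)C=C | intermediate
17 | (5R)-5-ethenyl-4-methyl-2,5-dihydrofuran-2-ol (C2 epimers) | OC1C=C(C)[C@H](O1)C=C | intermediate
18 | methyl (3S,4S,5Z,7R)-4,7-dihydroxy-6-methyl-2-methylidene-3-[(1R,3R)-3-methyl-1-(tigloyloxy)-3-(triethylsilyloxy)pent-4-en-1-yl]nona-5,8-dienoate | C=C(C(=O)OC)[C@@H]([C@@H](O)/C=C(/C)[C@H](O)C=C)[C@H](OC(=O)/C(C)=C/C)C[C@@](C)(O[Si](CC)(CC)CC)C=C | intermediate
19 | (4R,5S)-5-[(1Z,3R)-3-hydroxy-2-methylpenta-1,4-dien-1-yl]-3-methylidene-4-[(1R,3R)-3-methyl-1-(tigloyloxy)-3-(triethylsilyloxy)pent-4-en-1-yl]oxolan-2-one | C=C1C(=O)O[C@@H](/C=C(/C)[C@H](O)C=C)[C@H]1[C@H](OC(=O)/C(C)=C/C)C[C@@](C)(O[Si](CC)(CC)CC)C=C | intermediate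
20 | (3aR,4R,6R,7Z,9R,10Z,11aS)-9-hydroxy-6,10-dimethyl-3-methylidene-2-oxo-6-(triethylsilyloxy)-2,3,3a,4,5,6,9,11a-octahydrocyclodeca[b]furan-4-yl (2E)-2-methylbut-2-enoate | C=C1C(=O)O[C@H]2/C=C(/C)[C@H](O)/C=C\[C@](C)(O[Si](CC)(CC)CC)C[C@@H](OC(=O)/C(C)=C/C)[C@@H]12 | intermediate
21 | (3aR,4R,6R,7Z,9R,10Z,11aS)-6,9-dihydroxy-6,10-dimethyl-3-methylidene-2-oxo-2,3,3a,4,5,6,9,11a-octahydrocyclodeca[b]furan-4-yl (2E)-2-methylbut-2-enoate | C=C1C(=O)O[C@H]2/C=C(/C)[C@H](O)/C=C\[C@](C)(O)C[C@@H](OC(=O)/C(C)=C/C)[C@@H]12 | target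

**Step count**
Total steps: 11. Longest linear sequence: 9 (steps 1–6, 9, 10, 11).

**Three steps most likely to fail**

Step 7 (the proposed NHC annulation). Acrolein may self-annulate or polymerise, the enantioselectivity may be low, and the base may isomerise 16. The fallback uses known chemistry, sets out from 15 and comes back at 16. A Zn–ProPhenol-catalysed asymmetric addition of methyl propiolate to acrolein gives methyl (4R)-4-hydroxyhex-5-en-2-ynoate F1. Syn-carbocupration with Me2CuLi (THF, −78 °C) then places the methyl group on C4, and the resulting (Z)-hydroxy enoate lactonises on work-up to 16.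

Step 9 (indium Barbier coupling). The lactol can dehydrate to 3-methyl-2-vinylfuran, and the facial selectivity at C7 rests on a conformational model. The fallback puts C6/C7 under catalyst control, sets out from 16 and 12 and comes back at 19. Compound 16 is opened with MeNH(OMe)·HCl/Me3Al to (2Z,4R)-4-hydroxy-N-methoxy-N,3-dimethylhexa-2,5-dienamide F2. This is silylated (TESCl, imidazole) to (2Z,4R)-N-methoxy-N,3-dimethyl-4-(triethylsilyloxy)hexa-2,5-dienamide F3 and reduced (DIBAL-H, −78 °C) to (2Z,4R)-3-methyl-4-(triethylsilyloxy)hexa-2,5-dienal F4. Compound 12 is acetylated to methyl (4R,6R)-3-acetoxy-6-methyl-2-methylidene-4-(tigloyloxy)-6-(triethylsilyloxy)oct-7-enoate F5. Copper-catalysed SN2' borylation with B2pin2 then gives methyl (2E,4R,6R)-6-methyl-2-[(4,4,5,5-tetramethyl-1,3,2-dioxaborolan-2-yl)methyl]-4-(tigloyloxy)-6-(triethylsilyloxy)octa-2,7-dienoate F6. Chiral phosphoric acid (TRIP)-catalysed allylboration of F4 with F6, followed by lactonisation, gives the O3,O10-bis(triethylsilyl) ether of 19 F7. Its secondary allylic silyl ether is removed selectively (PPTS, MeOH, 0 °C) to give 19.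

Step 10 (ring-closing metathesis). The exocyclic methylene can compete for the C1 vinyl (six-ring closure), and oligomerisation is possible. The fallback masks the methylene lactone, sets out from 19 and comes back at 20. Conjugate addition of Me2NH (THF, 0 °C) gives the 3-[(dimethylamino)methyl] lactone of 19 F8. Ring-closing metathesis of its TsOH salt gives the ring-closed 3-[(dimethylamino)methyl] analogue of 20 F9. Quaternisation with MeI and elimination with NaHCO3 then regenerate the methylene lactone 20.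

Further compounds
F1 | step 7 | methyl (4R)-4-hydroxyhex-5-en-2-ynoate | COC(=O)C#C[C@H](O)C=C
F2 | step 9 | (2Z,4R)-4-hydroxy-N-methoxy-N,3-dimethylhexa-2,5-dienamide | CON(C)C(=O)/C=C(/C)[C@H](O)C=C
F3 | step 9 | (2Z,4R)-N-methoxy-N,3-dimethyl-4-(triethylsilyloxy)hexa-2,5-dienamide | CON(C)C(=O)/C=C(/C)[C@H](O[Si](CC)(CC)CC)C=C
F4 | step 9 | (2Z,4R)-3-methyl-4-(triethylsilyloxy)hexa-2,5-dienal | O=C/C=C(/C)[C@H](O[Si](CC)(CC)CC)C=C
F5 | step 9 | methyl (4R,6R)-3-acetoxy-6-methyl-2-methylidene-4-(tigloyloxy)-6-(triethylsilyloxy)oct-7-enoate (C3 epimers) | C=C[C@](C)(O[Si](CC)(CC)CC)C[C@@H](OC(=O)/C(C)=C/C)C(OC(C)=O)C(=C)C(=O)OC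
F6 | step 9 | methyl (2E,4R,6R)-6-methyl-2-[(4,4,5,5-tetramethyl-1,3,2-dioxaborolan-2-yl)methyl]-4-(tigloyloxy)-6-(triethylsilyloxy)octa-2,7-dienoate | C=C[C@](C)(O[Si](CC)(CC)CC)C[C@@H](OC(=O)/C(C)=C/C)/C=C(\CB1OC(C)(C)C(C)(C)O1)C(=O)OC
F7 | step 9 | O3,O10-bis(triethylsilyl) ether of 19 | C=C1C(=O)O[C@@H](/C=C(/C)[C@H](O[Si](CC)(CC)CC)C=C)[C@H]1[C@H](OC(=O)/C(C)=C/C)C[C@@](C)(O[Si](CC)(CC)CC)C=C
F8 | step 10 | 3-[(dimethylamino)methyl] lactone from 19 (C3 epimers) | CN(C)CC2C(=O)O[C@@H](/C=C(/C)[C@H](O)C=C)[C@H]2[C@H](OC(=O)/C(C)=C/C)C[C@@](C)(O[Si](CC)(CC)CC)C=C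
F9 | step 10 | ring-closed 3-[(dimethylamino)methyl] analogue of 20 (C3 epimers) | CN(C)CC3C(=O)O[C@H]2/C=C(/C)[C@H](O)/C=C\[C@](C)(O[Si](CC)(CC)CC)C[C@@H](OC(=O)/C(C)=C/C)[C@@H]32
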